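**Retrosynthetic overview**

1. The oxane ring is made last, by 6-endo bromoetherification of the tertiary homoprenyl carbinol 21; 21 comes from chelation-controlled addition of a homoprenyl Grignard reagent to the cis-hydroxy ketone 18.
2. Ring A is closed by forming its CH2–CHBr bond: a TiCl4-mediated, chloride-terminated cyclisation of the acyclic 2-methylidene ketone 15 onto its own (E)-bromoalkene, which also forms the C–Cl bond and sets three stereocentres (15 → 17).
3. Enabling feature: ring A carries a secondary bromide next to a tertiary chloride, trans to each other (CHBr–C(CH3)Cl), which is the imprint of anti addition of carbon and chloride across an (E)-1-bromo-2-methylalkene. The ring carbon that bears the oxane's quaternary C–O carbon lies between the ring CH2 and the carbinol carbon, so at the acetyl oxidation level it is the α-carbon of an acceptor CH2=C(COCH3)–CH(OSi).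
4. 15 comes from an Evans aldol of imide 8 with aldehyde 4 (the auxiliary sets the carbinol centre), Weinreb amide/MeMgBr, and sulfoxide elimination to unveil the methylidene; 4 comes from but-3-yn-1-ol by carboalumination–bromination.
5. Order of ring formation: ring A (cyclohexane) first, oxane ring second.

Key step: step 9

Remark: compounds 1, 5, 6 and 19 and all named reagents are taken as commercial; aldehyde 4 and enone 15 are used without storage.

**Step 1**
Reactants: 1 but-3-yn-1-ol
Product: 3 (3E)-4-bromo-3-methylbut-3-en-1-ol, via alkenylalane 2 (not isolated)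
Conditions: Me3Al (3 equiv), Cp2ZrCl2 (0.25 equiv), CH2Cl2, 0 °C → rt; then NBS, THF, −30 → 0 °C
Reagents that add atoms: trimethylaluminium, C[Al](C)C; N-bromosuccinimide, BrN1C(=O)CCC1=O
Why: Negishi zirconium-catalysed carboalumination adds CH3 and Al syn across the terminal alkyne (CH3 to the internal carbon), and brominolysis of the alkenyl–Al bond with retention should give the E bromoalkene with Br cis to CH3.

**Step 2**
Reactants: 3 (3E)-4-bromo-3-methylbut-3-en-1-ol
Product: 4 (3E)-4-bromo-3-methylbut-3-enal
Conditions: Dess–Martin periodinane, NaHCO3, CH2Cl2, 0 °C → rt; used crude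
Reagents that add atoms: none
Why: Dess–Martin oxidation is neutral enough to stop at the β,γ-unsaturated aldehyde without moving the double bond into conjugation.

**Step 3**
Reactants: 5 3-(phenylsulfanyl)propanoic acid; 6 (4R)-4-benzyl-1,3-oxazolidin-2-one
Product: 8 (4R)-4-benzyl-3-[3-(phenylsulfanyl)propanoyl]-1,3-oxazolidin-2-one, via mixed pivalic anhydride 7 (not isolated)
Conditions: PivCl, Et3N, THF, −20 °C; then LiCl, 6, −20 °C → rt
Reagents that add atoms: none
Why: N-acylation of an oxazolidinone through a mixed pivalic anhydride (LiCl/Et3N protocol) is a standard imide synthesis; the phenylsulfanylmethyl group is the masked methylidene.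

**Step 4**
Reactants: 8 (4R)-4-benzyl-3-[3-(phenylsulfanyl)propanoyl]-1,3-oxazolidin-2-one; 4 (3E)-4-bromo-3-methylbut-3-enal
Product: 10 (4R)-4-benzyl-3-[(2R,3S,5E)-6-bromo-3-hydroxy-5-methyl-2-[(phenylsulfanyl)methyl]hex-5-enoyl]-1,3-oxazolidin-2-one, via boron enolate 9 (not isolated)
Conditions: Bu2BOTf, i-Pr2NEt, CH2Cl2, −78 → 0 °C; then 4, −78 → −10 °C; MeOH, pH 7 buffer (no peroxide)
Reagents that add atoms: none
Why: Evans syn-aldol reaction: the Z boron enolate reacts through a Zimmerman–Traxler chair in which the (R)-benzyl auxiliary fixes the aldehyde face, which should give the (3S) carbinol (the α-centre is destroyed later); the peroxide-free work-up keeps the sulfide.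

**Step 5**
Reactants: 10 (the aldol adduct)
Product: 11 (2R,3S,5E)-6-bromo-3-hydroxy-N-methoxy-N,5-dimethyl-2-[(phenylsulfanyl)methyl]hex-5-enamide
Conditions: Me3Al, MeNH(OMe)·HCl, CH2Cl2, −20 → 0 °C; aq Rochelle salt
Reagents that add atoms: N,O-dimethylhydroxylamine hydrochloride, CNOC.Cl
Why: Weinreb transamidation with the aluminium amide, assisted by the free β-hydroxyl, removes the auxiliary under conditions that should not cause retro-aldol cleavage.

**Step 6**
Reactants: 11 (the hydroxy Weinreb amide)
Product: 12 (2R,3S,5E)-6-bromo-3-[(tert-butyldimethylsilyl)oxy]-N-methoxy-N,5-dimethyl-2-[(phenylsulfanyl)methyl]hex-5-enamide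
Conditions: TBSOTf, 2,6-lutidine, CH2Cl2, −78 → 0 °C
Reagents that add atoms: tert-butyldimethylsilyl triflate, CC(C)(C)[Si](C)(C)OS(=O)(=O)C(F)(F)F
Why: Silylation of the secondary alcohol with a silyl triflate and a hindered base is routine; the bulky TBS ether is chosen because it does not chelate in step 9.

**Step 7**
Reactants: 12 (the silylated Weinreb amide)
Product: 13 (3R,4S,6E)-7-bromo-4-[(tert-butyldimethylsilyl)oxy]-6-methyl-3-[(phenylsulfanyl)methyl]hept-6-en-2-one
Conditions: MeMgBr (3 equiv), THF, −20 → 0 °C; aq NH4Cl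
Reagents that add atoms: methylmagnesium bromide, C[Mg]Br
Why: Grignard addition to a Weinreb amide should stop at the methyl ketone because the chelated tetrahedral intermediate survives until work-up.

**Step 8**
Reactants: 13 (the sulfide ketone)
Product: 15 (4S,6E)-7-bromo-4-[(tert-butyldimethylsilyl)oxy]-6-methyl-3-methylidenehept-6-en-2-one, via sulfoxide 14 (not isolated)
Conditions: mCPBA (1.0 equiv), CH2Cl2, −78 °C; then toluene, CaCO3, 90 °C
Reagents that add atoms: none
Why: Chemoselective S-oxidation followed by thermal syn-elimination of the sulfoxide (sulfoxide pyrolysis) towards its only β-hydrogen, which is α to the ketone, should unveil the 2-methylidene ketone without touching the silyl ether.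

**Step 9**
Reactants: 15 (the 2-methylidene ketone)
Product: 17 1-[(1R,2S,4S,5S)-5-bromo-2-[(tert-butyldimethylsilyl)oxy]-4-chloro-4-methylcyclohexyl]ethan-1-one, via titanium enolate 16 (not isolated)
Conditions: TiCl4 (2 equiv), 2,6-di-tert-butylpyridine (0.2 equiv), CH2Cl2, −78 → −40 °C; then MeOH, −78 °C; H2O
Reagents that add atoms: titanium tetrachloride, Cl[Ti](Cl)(Cl)Cl
Why: Proposed new method: TiCl4 on the acetyl oxygen makes the 2-methylidene ketone a cationic acceptor whose CH2 terminus is attacked by the bromine-bearing carbon of the (E)-bromoalkene, the only regiochemistry that gives a six-membered ring and a tertiary, bromine-stabilised cation; chloride from the chlorotitanate quenches that cation to leave enolate 16, which is C-protonated on the cold quench, and the closest known reactions are Lewis-acid-initiated enone–alkene cation–olefin cyclisations terminated by chloride and the Markovnikov anti addition of electrophiles to 1-bromo-2-methylalkenes. Ring A closes in a 6-endo-trig mode at the enone terminus (the bromoalkene is also endocyclic) through a chair transition state. The CHBr centre is set by the E geometry of the bromoalkene (Br equatorial) together with the face imposed by the silyloxy carbinol centre, whose C–O bond stands axial to avoid A(1,3) strain with the coplanar acetyl group; the C(CH3)Cl centre is set by chloride entering anti to the new C–C bond and anti to bromine, on the face away from the axial silyl ether. The acetyl-bearing centre is set by kinetic protonation of the exocyclic enolate anti to the adjacent axial silyloxy group, which should give the cis-2-silyloxy ketone. The step needs facial selectivity (secured by the allylic silyl ether and its non-chelating TBS group), regioselectivity for attack through the CHBr carbon (secured by the methyl group that makes the cation tertiary and by six- over five-membered closure), chemoselectivity over reversible conjugate addition of chloride (the C–C closure is irreversible), and no equilibration of the kinetically set acetyl centre (cold, non-basic quench).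

**Step 10**
Reactants: 17 (the silyloxy ketone)
Product: 18 1-[(1R,2S,4S,5S)-5-bromo-4-chloro-2-hydroxy-4-methylcyclohexyl]ethan-1-one
Conditions: HF·pyridine, pyridine, THF, 0 °C → rt
Reagents that add atoms: none
Why: Buffered fluoride desilylation should free the hydroxyl without enolising the epimerisable acetyl-bearing carbon or eliminating the β-oxygen.

**Step 11**
Reactants: 18 (the hydroxy ketone); 19 5-bromo-2-methylpent-2-ene
Product: 21 (1S,2R,4S,5S)-4-bromo-5-chloro-2-[(2S)-2-hydroxy-6-methylhept-5-en-2-yl]-5-methylcyclohexan-1-ol, via Grignard reagent 20 (not isolated)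
Conditions: 19, Mg, Et2O, rt; then 18 (to 3 equiv of 20), CH2Cl2, −78 → −40 °C; aq NH4Cl
Reagents that add atoms: none
Why: Cram-chelate (1,3) controlled Grignard addition: the magnesium alkoxide of the cis hydroxyl chelates the ketone, and attack on the chelate face opposite the ring CH2 should give the (S) tertiary carbinol; the halides are inert at this temperature.

**Step 12**
Reactants: 21 (the diol)
Product: 22 (1S,2R,4S,5S)-4-bromo-2-[(2S,5R)-5-bromo-2,6,6-trimethyloxan-2-yl]-5-chloro-5-methylcyclohexan-1-ol
Conditions: 2,4,4,6-tetrabromocyclohexa-2,5-dienone (TBCO, 1.1 equiv), MeNO2, 4 Å MS, 0 °C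
Reagents that add atoms: 2,4,4,6-tetrabromocyclohexa-2,5-dienone, O=C1C(Br)=CC(Br)(Br)C=C1Br
Why: Bromoetherification (bromonium-induced 6-endo cyclisation): the tertiary hydroxyl opens the bromonium ion at the more substituted carbon, and a chair transition state with the cyclohexyl group equatorial should place bromine equatorial and cis to the oxane methyl, i.e. (5R).

**Compound list**

1 | but-3-yn-1-ol | C#CCCO | starting material
2 | dimethyl[(1E)-4-[(dimethylalumanyl)oxy]-2-methylbut-1-en-1-yl]alumane (alkenylalane, not isolated) | C/C(CCO[Al](C)C)=C\[Al](C)C | intermediate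
3 | (3E)-4-bromo-3-methylbut-3-en-1-ol | OCC/C(C)=C/Br | intermediate
4 | (3E)-4-bromo-3-methylbut-3-enal | O=CC/C(C)=C/Br | intermediate
5 | 3-(phenylsulfanyl)propanoic acid | OC(=O)CCSc1ccccc1 | starting material
6 | (4R)-4-benzyl-1,3-oxazolidin-2-one | O=C1N[C@H](Cc2ccccc2)CO1 | starting material
7 | 2,2-dimethylpropanoic 3-(phenylsulfanyl)propanoic anhydride (mixed pivalic anhydride, not isolated) | CC(C)(C)C(=O)OC(=O)CCSc1ccccc1 | intermediate
8 | (4R)-4-benzyl-3-[3-(phenylsulfanyl)propanoyl]-1,3-oxazolidin-2-one | O=C(CCSc1ccccc1)N1[C@H](Cc2ccccc2)COC1=O | intermediate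
9 | (Z)-dibutylboron enolate of 8 (not isolated) | CCCCB(CCCC)O/C(=C\CSc1ccccc1)N1[C@H](Cc2ccccc2)COC1=O | intermediate
10 | (4R)-4-benzyl-3-[(2R,3S,5E)-6-bromo-3-hydroxy-5-methyl-2-[(phenylsulfanyl)methyl]hex-5-enoyl]-1,3-oxazolidin-2-one | O=C([C@H](CSc1ccccc1)[C@@H](O)C/C(C)=C/Br)N1[C@H](Cc2ccccc2)COC1=O | intermediate
11 | (2R,3S,5E)-6-bromo-3-hydroxy-N-methoxy-N,5-dimethyl-2-[(phenylsulfanyl)methyl]hex-5-enamide | CON(C)C(=O)[C@H](CSc1ccccc1)[C@@H](O)C/C(C)=C/Br | intermediate
12 | (2R,3S,5E)-6-bromo-3-[(tert-butyldimethylsilyl)oxy]-N-methoxy-N,5-dimethyl-2-[(phenylsulfanyl)methyl]hex-5-enamide | CON(C)C(=O)[C@H](CSc1ccccc1)[C@@H](O[Si](C)(C)C(C)(C)C)C/C(C)=C/Br | intermediate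
13 | (3R,4S,6E)-7-bromo-4-[(tert-butyldimethylsilyl)oxy]-6-methyl-3-[(phenylsulfanyl)methyl]hept-6-en-2-one | CC(=O)[C@H](CSc1ccccc1)[C@@H](O[Si](C)(C)C(C)(C)C)C/C(C)=C/Br | intermediate
14 | (3R,4S,6E)-7-bromo-4-[(tert-butyldimethylsilyl)oxy]-6-methyl-3-[(phenylsulfinyl)methyl]hept-6-en-2-one (sulfoxide, both S-epimers, not isolated) | CC(=O)[C@H](CS(=O)c1ccccc1)[C@@H](O[Si](C)(C)C(C)(C)C)C/C(C)=C/Br | intermediate
15 | (4S,6E)-7-bromo-4-[(tert-butyldimethylsilyl)oxy]-6-methyl-3-methylidenehept-6-en-2-one | CC(=O)C(=C)[C@@H](O[Si](C)(C)C(C)(C)C)C/C(C)=C/Br | intermediate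
16 | trichlorotitanium enolate of 17 (not isolated) | CC(O[Ti](Cl)(Cl)Cl)=C1C[C@H](Br)[C@@](C)(Cl)C[C@@H]1O[Si](C)(C)C(C)(C)C | intermediate
17 | 1-[(1R,2S,4S,5S)-5-bromo-2-[(tert-butyldimethylsilyl)oxy]-4-chloro-4-methylcyclohexyl]ethan-1-one | CC(=O)[C@@H]1C[C@H](Br)[C@@](C)(Cl)C[C@@H]1O[Si](C)(C)C(C)(C)C | intermediate
18 | 1-[(1R,2S,4S,5S)-5-bromo-4-chloro-2-hydroxy-4-methylcyclohexyl]ethan-1-one | CC(=O)[C@@H]1C[C@H](Br)[C@@](C)(Cl)C[C@@H]1O | intermediate
19 | 5-bromo-2-methylpent-2-ene | CC(C)=CCCBr | starting material
20 | (4-methylpent-3-en-1-yl)magnesium bromide (not isolated) | CC(C)=CCC[Mg]Br | intermediate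
21 | (1S,2R,4S,5S)-4-bromo-5-chloro-2-[(2S)-2-hydroxy-6-methylhept-5-en-2-yl]-5-methylcyclohexan-1-ol | O[C@](C)([C@@H]1C[C@H](Br)[C@@](C)(Cl)C[C@@H]1O)CCC=C(C)C | intermediate
22 | (1S,2R,4S,5S)-4-bromo-2-[(2S,5R)-5-bromo-2,6,6-trimethyloxan-2-yl]-5-chloro-5-methylcyclohexan-1-ol | CC1(C)O[C@](C)([C@@H]2C[C@H](Br)[C@@](C)(Cl)C[C@@H]2O)CC[C@H]1Br | target

**Step count and risks**

Total step count: 12. Longest linear sequence: 11 steps (1 → 3 → 4 → 10 → 11 → 12 → 13 → 15 → 17 → 18 → 21 → 22); step 3 is a one-step branch.

Steps most likely to fail: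

1. Step 9 (proposed new method). The weakly nucleophilic bromoalkene may fail to intercept the activated enone before chloride adds in a conjugate sense or the allylic silyl ether ionises. The tertiary cation may lose a proton instead of capturing chloride. Partial chelation of titanium by the silyl ether would reverse the chair preference, and the acetyl-bearing centre may equilibrate on quenching.
Fallback with known chemistry, setting out from 4 and coming back at 17: 4 is treated with TBSOTf/Et3N to give the silyl dienol ether (1E,3E)-4-bromo-1-[(tert-butyldimethylsilyl)oxy]-3-methylbuta-1,3-diene F1 (only the 1E isomer reacts on). An enantioselective endo Diels–Alder reaction of F1 with but-3-en-2-one is then run with the triflimide-activated 3,3-diphenyl-1-(o-tolyl)tetrahydropyrrolo[1,2-c][1,3,2]oxazaborole, using the catalyst enantiomer that delivers the (1R,2S,5S) adduct. This should give 1-[(1R,2S,5S)-5-bromo-2-[(tert-butyldimethylsilyl)oxy]-4-methylcyclohex-3-en-1-yl]ethan-1-one F2 with acetyl, silyloxy and bromine all cis. Markovnikov hydrochlorination of the trisubstituted ring alkene (HCl, CH2Cl2, −78 °C), with the allylic bromine bridging the tertiary cation so that chloride enters trans to it, should then give 17. In this fallback ring A is made by cycloaddition rather than by a single ring-closing bond.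

2. Step 12. Closure may go 5-exo to the oxolane instead of 6-endo, and facial selectivity in bromonium formation may be poor.
Fallback, setting out from 21 and coming back at 22: oxymercuration–cyclisation of 21 with Hg(OCOCF3)2 in CH2Cl2, then aqueous KBr, should give bromo[(3R,6S)-6-[(1R,2S,4S,5S)-5-bromo-4-chloro-2-hydroxy-4-methylcyclohexyl]-2,2,6-trimethyloxan-3-yl]mercury F5. Strict Markovnikov attack of the tertiary hydroxyl enforces the six-membered ring, and anti addition through a chair places mercury equatorial. Brominolysis of the C–Hg bond with Br2 in pyridine, which proceeds with retention, should then give 22.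

3. Step 11. The Grignard reagent may enolise the ketone or trigger retro-aldol cleavage of the magnesium aldolate, and chelation control at the new quaternary carbinol may be incomplete.
Fallback, setting out from 17 and coming back at 21: kinetic deprotonation of the methyl ketone 17 (LDA, THF, −78 °C) and alkylation with 1-bromo-3-methylbut-2-ene should give 1-[(1R,2S,4S,5S)-5-bromo-2-[(tert-butyldimethylsilyl)oxy]-4-chloro-4-methylcyclohexyl]-5-methylhex-4-en-1-one F3. Felkin–Anh addition of MeLi (Et2O, −78 °C), anti to the silyloxy-bearing ring branch and without chelation, should give (2S)-2-[(1R,2S,4S,5S)-5-bromo-2-[(tert-butyldimethylsilyl)oxy]-4-chloro-4-methylcyclohexyl]-6-methylhept-5-en-2-ol F4. Here the order in which methyl and homoprenyl are introduced is inverted, so the opposite facial rule leads to the same (S) centre. HF·pyridine then gives 21.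

**Further compounds**

F1 | step 9 | (1E,3E)-4-bromo-1-[(tert-butyldimethylsilyl)oxy]-3-methylbuta-1,3-diene | CC(C)(C)[Si](C)(C)O/C=C/C(C)=C/Br
F2 | step 9 | 1-[(1R,2S,5S)-5-bromo-2-[(tert-butyldimethylsilyl)oxy]-4-methylcyclohex-3-en-1-yl]ethan-1-one | CC(=O)[C@@H]1C[C@H](Br)C(C)=C[C@@H]1O[Si](C)(C)C(C)(C)C
F3 | step 11 | 1-[(1R,2S,4S,5S)-5-bromo-2-[(tert-butyldimethylsilyl)oxy]-4-chloro-4-methylcyclohexyl]-5-methylhex-4-en-1-one | CC(C)=CCCC(=O)[C@@H]1C[C@H](Br)[C@@](C)(Cl)C[C@@H]1O[Si](C)(C)C(C)(C)C
F4 | step 11 | (2S)-2-[(1R,2S,4S,5S)-5-bromo-2-[(tert-butyldimethylsilyl)oxy]-4-chloro-4-methylcyclohexyl]-6-methylhept-5-en-2-ol | O[C@](C)([C@@H]1C[C@H](Br)[C@@](C)(Cl)C[C@@H]1O[Si](C)(C)C(C)(C)C)CCC=C(C)C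
F5 | step 12 | bromo[(3R,6S)-6-[(1R,2S,4S,5S)-5-bromo-4-chloro-2-hydroxy-4-methylcyclohexyl]-2,2,6-trimethyloxan-3-yl]mercury | CC1(C)O[C@](C)([C@@H]2C[C@H](Br)[C@@](C)(Cl)C[C@@H]2O)CC[C@H]1[Hg]Br
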